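**Strategy.** Everything rests on cutting the O4–C3a bond of the tetrahydrofuran ring (C3a, O4, C5, C6, C6a) and, with it, the benzylic C–OAr bond. Two features are exploited. O4 sits β to the lactone carbonyl C2, so O4–C3a is an oxa-Michael bond to a butenolide (C3=C3a). O4 on C5 and the aryloxy oxygen on the benzylic carbon are vicinal and threo, the signature of a cis-epoxide opened with inversion. In one operation the 7-OH of (S)-pinocembrin opens the epoxide and the released alkoxide closes the last ring 5-exo-trig, setting the benzylic centre and C3a. The precursor is a monocyclic (R)-γ-substituted butenolide carrying a (2S,3R)-cis-phenyloxirane.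

Key step: step 7

Assumption: (R)-epichlorohydrin and (2S)-pinocembrin (the natural enantiomer) are bought as single enantiomers; locants C2 to C6a follow furo[3,2-b]furan-2-one numbering.

Step 1
Reactants: 1 (R)-epichlorohydrin; 2 phenylacetylene
Product: 4 (R)-1-chloro-5-phenylpent-4-yn-2-ol, via lithium phenylacetylide 3 (not isolated)
Conditions: 2, n-BuLi, THF, −78 °C; BF3·OEt2; then 1, −78 °C; aq. NH4Cl
Reagents that add atoms: none
Why: BF3-mediated alkynylation of an epoxide by a lithium acetylide should occur at the unsubstituted oxirane carbon at −78 °C, leaving the C–Cl bond and the stereocentre untouched, so the R configuration is carried over from 1.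

Step 2
Reactants: 4 (R)-1-chloro-5-phenylpent-4-yn-2-ol
Product: 6 (R)-6-phenylhex-1-en-5-yn-3-ol, via propargyl oxirane 5 (not isolated)
Conditions: Me3S+ I− (4 equiv), n-BuLi, THF, −10 °C; then 4, −10 °C to rt
Reagents that add atoms: trimethylsulfonium iodide, C[S+](C)C.[I-]
Why: Excess dimethylsulfonium methylide should first close the chlorohydrin to the terminal epoxide, then open it at CH2 and eliminate Me2S from the β-oxido sulfonium salt (one-carbon homologation of a terminal epoxide to an allylic alcohol); the carbinol centre is not involved and stays R.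

Step 3
Reactants: 6 (R)-6-phenylhex-1-en-5-yn-3-ol
Product: 7 (R)-6-phenylhex-1-en-5-yn-3-yl acrylate
Conditions: acryloyl chloride, Et3N, DMAP (cat.), CH2Cl2, 0 °C
Reagents that add atoms: acryloyl chloride, C=CC(=O)Cl
Why: Standard DMAP-catalysed O-acylation of a secondary allylic alcohol with an acid chloride; no stereocentre is touched.

Step 4
Reactants: 7 (R)-6-phenylhex-1-en-5-yn-3-yl acrylate
Product: 8 (R)-5-(3-phenylprop-2-yn-1-yl)furan-2(5H)-one
Conditions: second-generation Grubbs catalyst RuCl2(=CHPh)(PCy3)(H2IMes) (5 mol%), CH2Cl2 (5 mM), reflux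
Reagents that add atoms: none
Why: Ring-closing metathesis of an allyl acrylate to a butenolide: the catalyst should load at the vinyl group and close onto the acrylate, while the internal aryl alkyne sits too close to the carbene for a ring-closing enyne mode and should be left alone at high dilution; the γ-centre is retained.

Step 5
Reactants: 8 (R)-5-(3-phenylprop-2-yn-1-yl)furan-2(5H)-one
Product: 9 (R)-5-[(Z)-3-phenylprop-2-en-1-yl]furan-2(5H)-one
Conditions: H2 (1 atm), Lindlar catalyst (Pd/CaCO3 poisoned with Pb(OAc)2), quinoline, EtOAc, rt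
Reagents that add atoms: none
Why: Lindlar semihydrogenation delivers H2 syn to the alkyne from the poisoned Pd surface, which should give the Z-styrene and spare the electron-poor, conjugated butenolide alkene.

Step 6
Reactants: 9 (R)-5-[(Z)-3-phenylprop-2-en-1-yl]furan-2(5H)-one
Product: 10 (R)-5-{[(2S,3R)-3-phenyloxiran-2-yl]methyl}furan-2(5H)-one
Conditions: (R,R)-Jacobsen catalyst, MnCl[(R,R)-N,N′-bis(3,5-di-tert-butylsalicylidene)cyclohexane-1,2-diaminate] (5 mol%), mCPBA, NMO, CH2Cl2, −78 °C
Reagents that add atoms: mCPBA, O=C(OO)c1cccc(Cl)c1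
Why: Jacobsen epoxidation is at its best with cis-disubstituted aryl alkenes, and the electron-poor butenolide C=C should be inert to both the manganese-oxo species and mCPBA at −78 °C; the two new centres are set by the catalyst alone, the (R,R) ligand being chosen by analogy with the facial sense accepted for indene and cis-β-methylstyrene, and the low temperature should keep cis-to-trans leakage small.

Step 7
Reactants: 10 (R)-5-{[(2S,3R)-3-phenyloxiran-2-yl]methyl}furan-2(5H)-one; 11 (S)-pinocembrin
Product: 13 (3aR,5S,6aR)-5-[(S)-{[(2S)-5-hydroxy-4-oxo-2-phenyl-3,4-dihydro-2H-chromen-7-yl]oxy}(phenyl)methyl]tetrahydrofuro[3,2-b]furan-2(3H)-one, via hydroxy ether butenolide 12 (not isolated)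
Conditions: 11 (1.5 equiv), CsF (0.5 equiv), DMF, 50 °C
Reagents that add atoms: none
Why: The 7-phenoxide of 11, generated in small amount by CsF, should open the cis-epoxide of 10 at its benzylic carbon by SN2, and the secondary alkoxide of 12 thus released, held five atoms from the butenolide β-carbon, adds to it by oxa-Michael closure; the lactone enolate is protonated by further 11, which regenerates the phenoxide. The closest known reaction types are the phenoxide opening of 3-aryl oxiranes at the benzylic position and the alkoxide conjugate addition to γ-substituted butenolides that gives cis-fused furo[3,2-b]furanones, here run as one domino. One ring is closed, the tetrahydrofuran, in 5-exo-trig mode through the O4–C3a bond. The benzylic centre becomes S by inversion of the R oxirane carbon, C5 is carried unchanged from the other oxirane carbon, and C3a is fixed as R by C6a because only the cis 5/5 fusion is attainable, with the side chain on the convex face. The step needs attack at the benzylic and not the homobenzylic oxirane carbon, which benzylic SN2 activation and the branched CH2 neighbour of the other carbon should secure, and O-alkylation at the 7-OH only, which follows from the 5-OH being chelated to C4=O and far less acidic. It also needs flavanone C2 and butenolide C6a to survive, for which the medium holds no base stronger than the 7-phenoxide, a vinylogous carboxylate that disfavours enolisation at flavanone C3, with excess 11 as proton buffer.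

**Compound list**

1 | (R)-epichlorohydrin, (R)-2-(chloromethyl)oxirane | ClC[C@H]1CO1 | starting material
2 | phenylacetylene | C#Cc1ccccc1 | starting material
3 | lithium phenylacetylide | [Li]C#Cc1ccccc1 | intermediate (not isolated)
4 | (R)-1-chloro-5-phenylpent-4-yn-2-ol | ClC[C@H](O)CC#Cc1ccccc1 | intermediate
5 | (R)-2-(3-phenylprop-2-yn-1-yl)oxirane | C(C#Cc1ccccc1)[C@@H]1CO1 | intermediate (not isolated)
6 | (R)-6-phenylhex-1-en-5-yn-3-ol | C=C[C@H](O)CC#Cc1ccccc1 | intermediate
7 | (R)-6-phenylhex-1-en-5-yn-3-yl acrylate | C=CC(=O)O[C@@H](C=C)CC#Cc1ccccc1 | intermediate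
8 | (R)-5-(3-phenylprop-2-yn-1-yl)furan-2(5H)-one | O=C1C=C[C@@H](CC#Cc2ccccc2)O1 | intermediate
9 | (R)-5-[(Z)-3-phenylprop-2-en-1-yl]furan-2(5H)-one | O=C1C=C[C@@H](C/C=C\c2ccccc2)O1 | intermediate
10 | (R)-5-{[(2S,3R)-3-phenyloxiran-2-yl]methyl}furan-2(5H)-one | O=C1C=C[C@@H](C[C@@H]2O[C@@H]2c2ccccc2)O1 | intermediate
11 | (S)-pinocembrin, (2S)-5,7-dihydroxy-2-phenylchroman-4-one | O=C1C[C@@H](c2ccccc2)Oc2cc(O)cc(O)c12 | starting material
12 | (R)-5-[(2S,3S)-2-hydroxy-3-{[(2S)-5-hydroxy-4-oxo-2-phenyl-3,4-dihydro-2H-chromen-7-yl]oxy}-3-phenylpropyl]furan-2(5H)-one, present in the flask as its alkoxide | O=C1C=C[C@@H](C[C@H](O)[C@@H](Oc2cc(O)c3c(c2)O[C@H](c2ccccc2)CC3=O)c2ccccc2)O1 | intermediate (not isolated)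
13 | (3aR,5S,6aR)-5-[(S)-{[(2S)-5-hydroxy-4-oxo-2-phenyl-3,4-dihydro-2H-chromen-7-yl]oxy}(phenyl)methyl]tetrahydrofuro[3,2-b]furan-2(3H)-one | O=C1C[C@H]2O[C@H]([C@@H](Oc3cc(O)c4c(c3)O[C@H](c3ccccc3)CC4=O)c3ccccc3)C[C@H]2O1 | target

**Step count and risks**

Total step count: 7. Longest linear sequence: 7 steps (from 1 and 2 to 13); 11 enters in the last step.

Steps most likely to fail:

1. Step 7. The phenoxide may attack the homobenzylic oxirane carbon, the flavanone may open reversibly to its chalcone and lose the C2 configuration, or the butenolide may be deprotonated at its γ-carbon before cyclisation. The fallback sets out from 9 and comes back to the route at 13; it forms the aryl ether under neutral conditions. Catalytic osmium dihydroxylation of 9 (K2OsO2(OH)4, NMO, an indolinylcarbamate cinchona ligand, acetone/H2O) is a stereospecific syn addition and should give erythro diol (R)-5-[(2S,3R)-2,3-dihydroxy-3-phenylpropyl]furan-2(5H)-one F1, the wrong-face diastereomer being removed by chromatography. Catalytic DBU in CH2Cl2 should close F1 by the same 5-exo-trig oxa-Michael addition, still as the last ring closure, to bicyclic benzylic alcohol (3aR,5S,6aR)-5-[(R)-hydroxy(phenyl)methyl]tetrahydrofuro[3,2-b]furan-2(3H)-one F2; competition from 6-exo attack by the benzylic hydroxyl is the point to watch. A Mitsunobu reaction of F2 with 11 (PPh3, DIAD, THF, 0 °C) should then give 13 with inversion at the benzylic carbon, at the acidic 7-OH only.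

2. Step 6. There is no substrate bias, so facial selectivity depends wholly on the catalyst, and rotation in the stepwise oxygen transfer can leak cis alkene into trans epoxide. The fallback sets out from 9 and comes back to the route at 12; it replaces oxygen-atom transfer by concerted dihydroxylation and uses a cyclic sulfate as the epoxide equivalent. Diol F1 is made from 9 as described under step 7. SOCl2 and Et3N (CH2Cl2, 0 °C) should give cyclic sulfite (R)-5-{[(4S,5R)-2-oxido-5-phenyl-1,3,2-dioxathiolan-4-yl]methyl}furan-2(5H)-one F3, and RuCl3 (cat.) with NaIO4 (MeCN/CCl4/H2O, 0 °C) cyclic sulfate (R)-5-{[(4S,5R)-2,2-dioxido-5-phenyl-1,3,2-dioxathiolan-4-yl]methyl}furan-2(5H)-one F4, which has the configuration of 10. The phenoxide of 11 (Cs2CO3, acetone, rt) should attack its benzylic carbon with inversion to give sulfate monoester (2S,3S)-1-[(2R)-5-oxo-2,5-dihydrofuran-2-yl]-3-{[(2S)-5-hydroxy-4-oxo-2-phenyl-3,4-dihydro-2H-chromen-7-yl]oxy}-3-phenylpropan-2-yl hydrogen sulfate F5. Acid hydrolysis (cat. H2SO4, THF, H2O) returns 12, which is closed to 13 with CsF in DMF as in the second half of step 7.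

3. Step 4. The ruthenium carbene may be diverted into enyne metathesis with the internal alkyne, or the electron-poor acrylate may close so slowly that dimerisation wins. The fallback sets out from 4 and comes back to the route at 8; it builds the butenolide without metathesis. NaOH closes 4 to epoxide 5, here isolated. The dianion of (phenylselanyl)acetic acid (LDA, THF, 0 °C) should open 5 at CH2, and acid (AcOH, heat) lactonises to selenide lactone (5R)-3-(phenylselanyl)-5-(3-phenylprop-2-yn-1-yl)dihydrofuran-2(3H)-one F6. H2O2 (CH2Cl2, 0 °C) gives the selenoxide, whose syn-elimination can only take a ring C4–H and should deliver 8.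

**Further compounds**

F1 | step 7 | (R)-5-[(2S,3R)-2,3-dihydroxy-3-phenylpropyl]furan-2(5H)-one | O=C1C=C[C@@H](C[C@H](O)[C@H](O)c2ccccc2)O1
F2 | step 7 | (3aR,5S,6aR)-5-[(R)-hydroxy(phenyl)methyl]tetrahydrofuro[3,2-b]furan-2(3H)-one | O=C1C[C@H]2O[C@H]([C@H](O)c3ccccc3)C[C@H]2O1
F3 | step 6 | (R)-5-{[(4S,5R)-2-oxido-5-phenyl-1,3,2-dioxathiolan-4-yl]methyl}furan-2(5H)-one (mixture at sulfur) | O=C1C=C[C@@H](C[C@@H]2OS(=O)O[C@@H]2c2ccccc2)O1
F4 | step 6 | (R)-5-{[(4S,5R)-2,2-dioxido-5-phenyl-1,3,2-dioxathiolan-4-yl]methyl}furan-2(5H)-one | O=C1C=C[C@@H](C[C@@H]2OS(=O)(=O)O[C@@H]2c2ccccc2)O1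
F5 | step 6 | (2S,3S)-1-[(2R)-5-oxo-2,5-dihydrofuran-2-yl]-3-{[(2S)-5-hydroxy-4-oxo-2-phenyl-3,4-dihydro-2H-chromen-7-yl]oxy}-3-phenylpropan-2-yl hydrogen sulfate | O=C1C=C[C@@H](C[C@H](OS(=O)(=O)O)[C@@H](Oc2cc(O)c3c(c2)O[C@H](c2ccccc2)CC3=O)c2ccccc2)O1
F6 | step 4 | (5R)-3-(phenylselanyl)-5-(3-phenylprop-2-yn-1-yl)dihydrofuran-2(3H)-one (mixture at C3) | O=C1C([Se]c2ccccc2)C[C@@H](CC#Cc2ccccc2)O1
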